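**Retrosynthetic overview**

1. The target comes from a triol by selective acetylation of the allylic hydroxyl; the 2α-hydroxyl comes from catalysed hydroboration of a ring A alkene; the E side-chain alkene comes from a terminal alkyne by Negishi carboalumination and hydroxymethylation.
2. The C-7=C-8 alkene with its 8-methyl group comes from an 8-ketone through the enol triflate and iron-catalysed methylation.
3. Key step: ring B is made by one-carbon ring expansion of a trans-hydrindanone (β-oxido carbenoid 1,2-shift of the quaternary carbon); the new enolate is alkylated in the same flask with the side-chain precursor.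
4. Ring A is closed by ring-closing metathesis; the quaternary C-4 is set by α-face methylation of the bicyclic acid.
5. The first stereocentres come from a new chiral-lithium-amide-directed Michael addition/allylation of 2-methylcyclopent-2-en-1-one, but-3-enoic acid and allyl bromide. Ring order: five-membered ring (bought), then ring A, then ring B by expansion of the five-membered ring.

Note: ring positions are cited with labdane numbering (ring carbons C-1 to C-10, side chain C-11 to C-16, C-17 to C-20 on C-8, C-4, C-4 and C-10); β is the face of the angular methyl group, α the opposite face.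

**Route**

Step 1
Reactants: 1 2-methylcyclopent-2-en-1-one; 2 but-3-enoic acid; 3 3-bromoprop-1-ene (allyl bromide)
Product: 5 2-[(1S,2S)-2-methyl-3-oxo-2-(prop-2-en-1-yl)cyclopentyl]but-3-enoic acid (epimers at C-2 of the acid), via dilithium enolate-carboxylate 4 (not isolated)
Conditions: N,N′-bis[(R)-1-phenyl-2-(piperidin-1-yl)ethyl]propane-1,3-diamine (1.05 equiv), n-butyllithium (4.0 equiv), 2, THF, 0 °C; 1, −78 → −40 °C; 3, −78 → −20 °C; aq HCl (tetramine recovered by acid/base extraction)
Reagents that add atoms: none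
Why: Proposed new method: the C2-symmetric dilithium amide forms a mixed aggregate with doubly lithiated 2 and screens one face of its α-carbon, lithium bridging to the enone carbonyl gives a closed transition state for α-selective 1,4-addition (1,2-adducts revert), so the configuration fixed at the acid α-carbon is relayed to the ring carbon that becomes C-5, and the tetrasubstituted enolate is then allylated anti to the new substituent, which sets C-10; the closest known reactions are chiral-lithium-amide-directed (traceless auxiliary) conjugate additions of carboxylic acid enediolates to α,β-unsaturated esters and α-alkylations of β,γ-unsaturated acids, here extended to a cyclic α-methyl enone with enolate trapping, and the tetramine enantiomer (both are available) is to be confirmed in a pilot run.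

Step 2
Reactants: 5 2-[(1S,2S)-2-methyl-3-oxo-2-(prop-2-en-1-yl)cyclopentyl]but-3-enoic acid
Product: 6 (3aS,7aS)-7a-methyl-1-oxo-2,3,3a,4,7,7a-hexahydro-1H-indene-4-carboxylic acid (C-4 epimers)
Conditions: RuCl2(H2IMes)(PCy3)(=CHPh) (second-generation Grubbs catalyst, 3 mol %), CH2Cl2, 40 °C
Reagents that add atoms: none
Why: Ring-closing metathesis of the vinyl and allyl groups closes ring A with the C-2=C-3 alkene and loss of ethene; no stereocentre is touched, and the trans relationship from step 1 makes the hydrindanone trans-fused.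

Step 3
Reactants: 6 (3aS,7aS)-7a-methyl-1-oxo-2,3,3a,4,7,7a-hexahydro-1H-indene-4-carboxylic acid
Product: 8 methyl (3aR,4S,7aS)-4,7a-dimethyl-1-oxo-2,3,3a,4,7,7a-hexahydro-1H-indene-4-carboxylate, via methylated carboxylic acid 7 (not isolated)
Conditions: lithium diisopropylamide (3.3 equiv), THF–DMPU, −78 → 0 °C; MeI (1.05 equiv), −78 °C; aq HCl; then K2CO3, MeI, DMF, rt
Reagents that add atoms: iodomethane, CI
Why: After threefold deprotonation the most basic carbon is C-4 (α to the carboxylate), so it is methylated first and from the α face because the β face is screened by the angular methyl group, which makes the carboxyl β (axial) and overwrites the earlier stereocentre at this carbon; carboxylate O-methylation then gives the ester (alkylation of a carboxylic acid dianion, then ester formation).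

Step 4
Reactants: 9 but-3-yn-1-ol
Product: 11 4-(trimethylsilyl)but-3-yn-1-ol, via O,C-bis(trimethylsilyl) intermediate 10 (not isolated)
Conditions: EtMgBr (2.1 equiv), THF, 0 °C → rt; Me3SiCl (2.1 equiv); aq HCl
Reagents that add atoms: chlorotrimethylsilane, C[Si](C)(C)Cl
Why: Double deprotonation, double silylation and acidic hydrolysis of the labile O–Si bond leave the C-silyl alkyne, which protects the acetylenic C–H through steps 6 to 8.

Step 5
Reactants: 11 4-(trimethylsilyl)but-3-yn-1-ol
Product: 12 4-(trimethylsilyl)but-3-yn-1-yl trifluoromethanesulfonate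
Conditions: Tf2O, 2,6-lutidine, CH2Cl2, −78 °C (used at once)
Reagents that add atoms: trifluoromethanesulfonic anhydride, O=S(=O)(OS(=O)(=O)C(F)(F)F)C(F)(F)F
Why: Standard O-sulfonylation gives a primary triflate that is reactive enough to alkylate a hindered enolate at low temperature, where elimination is slow.

Step 6
Reactants: 8 methyl (3aR,4S,7aS)-4,7a-dimethyl-1-oxo-2,3,3a,4,7,7a-hexahydro-1H-indene-4-carboxylate; 12 4-(trimethylsilyl)but-3-yn-1-yl trifluoromethanesulfonate
Product: 16 methyl (1S,4aS,5R,8aR)-1,4a-dimethyl-6-oxo-5-[4-(trimethylsilyl)but-3-yn-1-yl]-1,4,4a,5,6,7,8,8a-octahydronaphthalene-1-carboxylate, via lithium dibromomethyl carbinolate 13 (not isolated), via ring-expanded lithium enolate 14 (not isolated), via C-9 epimeric ketone 15 (not isolated)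
Conditions: CH2Br2, lithium 2,2,6,6-tetramethylpiperidide, THF, −78 °C; n-butyllithium, −78 → 0 °C; 12, THF, −78 → −30 °C; then DBU (cat.), CH2Cl2, rt
Reagents that add atoms: dibromomethane, BrCBr
Why: Nozaki–Yamamoto β-oxido carbenoid ring expansion: after addition of dibromomethyllithium and bromine–lithium exchange, the more substituted (quaternary C-10) carbon migrates with retention, which inserts C-9 between C-8 and C-10 and gives the C-8/C-9 enolate regiospecifically; this enolate is C-alkylated by the triflate from the α face, and DBU then equilibrates C-9 to the equatorial β side chain.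

Step 7
Reactants: 16 methyl (1S,4aS,5R,8aR)-1,4a-dimethyl-6-oxo-5-[4-(trimethylsilyl)but-3-yn-1-yl]-1,4,4a,5,6,7,8,8a-octahydronaphthalene-1-carboxylate
Product: 17 methyl (1S,4aS,5R,8aR)-1,4a-dimethyl-6-{[(trifluoromethyl)sulfonyl]oxy}-5-[4-(trimethylsilyl)but-3-yn-1-yl]-1,4,4a,5,8,8a-hexahydronaphthalene-1-carboxylate
Conditions: KN(SiMe3)2 (1.1 equiv), THF, −78 °C; PhNTf2
Reagents that add atoms: N-phenylbis(trifluoromethanesulfonimide), O=S(=O)(N(c1ccccc1)S(=O)(=O)C(F)(F)F)C(F)(F)F
Why: Kinetic deprotonation at the unhindered C-7 methylene and O-triflation fix the C-7=C-8 double bond (enol triflate formation); the hindered C-9 methine is not enolised, so its configuration is kept.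

Step 8
Reactants: 17 methyl (1S,4aS,5R,8aR)-1,4a-dimethyl-6-{[(trifluoromethyl)sulfonyl]oxy}-5-[4-(trimethylsilyl)but-3-yn-1-yl]-1,4,4a,5,8,8a-hexahydronaphthalene-1-carboxylate
Product: 18 methyl (1S,4aR,5S,8aR)-1,4a,6-trimethyl-5-[4-(trimethylsilyl)but-3-yn-1-yl]-1,4,4a,5,8,8a-hexahydronaphthalene-1-carboxylate
Conditions: MeMgBr (1.5 equiv), Fe(acac)3 (5 mol %), THF–NMP, −30 °C
Reagents that add atoms: methylmagnesium bromide, C[Mg]Br
Why: Iron-catalysed cross-coupling of the enol triflate with the Grignard reagent puts the C-8 methyl group on the preformed alkene; the hindered ester and the silyl alkyne are not attacked at −30 °C.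

Step 9
Reactants: 18 methyl (1S,4aR,5S,8aR)-1,4a,6-trimethyl-5-[4-(trimethylsilyl)but-3-yn-1-yl]-1,4,4a,5,8,8a-hexahydronaphthalene-1-carboxylate
Product: 20 [(1S,4aR,5S,8aR)-5-(but-3-yn-1-yl)-1,4a,6-trimethyl-1,4,4a,5,8,8a-hexahydronaphthalen-1-yl]methanol, via C-silylated alkynyl alcohol 19 (not isolated)
Conditions: i-Bu2AlH (3 equiv), CH2Cl2, −78 → 0 °C; aq potassium sodium tartrate; then K2CO3 (cat.), MeOH, rt
Reagents that add atoms: none
Why: Hydride reduction turns the neopentyl ester into the C-19 primary alcohol, and methanolysis cleaves the C–Si bond to free the terminal alkyne; no stereocentre is affected.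

Step 10
Reactants: 20 [(1S,4aR,5S,8aR)-5-(but-3-yn-1-yl)-1,4a,6-trimethyl-1,4,4a,5,8,8a-hexahydronaphthalen-1-yl]methanol
Product: 22 (2E)-5-[(1S,4aR,5S,8aR)-5-(hydroxymethyl)-2,5,8a-trimethyl-1,4,4a,5,8,8a-hexahydronaphthalen-1-yl]-3-methylpent-2-en-1-ol, via alkenylalane 21 (not isolated)
Conditions: AlMe3 (4 equiv), Cp2ZrCl2 (25 mol %), CH2Cl2, 0 °C → rt; n-butyllithium, THF, −78 °C; (CH2O)n, −78 °C → rt; aq NH4Cl
Reagents that add atoms: trimethylaluminium, C[Al](C)C; formaldehyde (as paraformaldehyde), C=O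
Why: Negishi zirconium-catalysed syn-carboalumination adds methyl to the inner and aluminium to the terminal alkyne carbon, and the alkenylalanate is hydroxymethylated with retention, which gives the E trisubstituted allylic alcohol only.

Step 11
Reactants: 22 (2E)-5-[(1S,4aR,5S,8aR)-5-(hydroxymethyl)-2,5,8a-trimethyl-1,4,4a,5,8,8a-hexahydronaphthalen-1-yl]-3-methylpent-2-en-1-ol
Product: 24 (2E)-5-[(1S,4aR,5S,7R,8aR)-7-hydroxy-5-(hydroxymethyl)-2,5,8a-trimethyl-1,4,4a,5,6,7,8,8a-octahydronaphthalen-1-yl]-3-methylpent-2-en-1-ol, via tris(catecholboryl) intermediate 23 (not isolated)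
Conditions: catecholborane (5 equiv), RhCl(PPh3)3 (5 mol %), THF, rt; then NaOH, H2O2, 0 °C
Reagents that add atoms: hydrogen peroxide, OO
Why: RhCl(PPh3)3-catalysed hydroboration attacks the cis-disubstituted ring A alkene but not the two trisubstituted alkenes, places boron at C-2 (C-3 is neopentyl) from the α face opposite the angular methyl and the axial C-4 substituent, and oxidation with retention gives the 2α (equatorial) alcohol.

Step 12
Reactants: 24 (2E)-5-[(1S,4aR,5S,7R,8aR)-7-hydroxy-5-(hydroxymethyl)-2,5,8a-trimethyl-1,4,4a,5,6,7,8,8a-octahydronaphthalen-1-yl]-3-methylpent-2-en-1-ol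
Product: 25 (2E)-5-[(1S,4aR,5S,7R,8aR)-7-hydroxy-5-(hydroxymethyl)-2,5,8a-trimethyl-1,4,4a,5,6,7,8,8a-octahydronaphthalen-1-yl]-3-methylpent-2-en-1-yl acetate
Conditions: AcCl (1.05 equiv), 2,4,6-collidine, CH2Cl2, −78 °C
Reagents that add atoms: acetyl chloride, CC(=O)Cl
Why: Sterically controlled acylation: the unhindered primary allylic hydroxyl reacts much faster than the neopentyl axial primary hydroxyl and the secondary ring hydroxyl.

**Compound list**

1 | 2-methylcyclopent-2-en-1-one | CC1=CCCC1=O | starting material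
2 | but-3-enoic acid | OC(=O)CC=C | starting material
3 | 3-bromoprop-1-ene (allyl bromide) | C=CCBr | starting material
4 | dilithium 2-[(1S)-2-methyl-3-oxidocyclopent-2-en-1-yl]but-3-enoate (epimers at C-2 of the butenoate) | [Li+].[Li+].[O-]C1=C(C)[C@H](C(C([O-])=O)C=C)CC1 | intermediate (not isolated)
5 | 2-[(1S,2S)-2-methyl-3-oxo-2-(prop-2-en-1-yl)cyclopentyl]but-3-enoic acid (allyl trans to the acid residue; epimers at C-2 of the acid) | O=C1CC[C@@H](C(C(=O)O)C=C)[C@]1(C)CC=C | intermediate
6 | (3aS,7aS)-7a-methyl-1-oxo-2,3,3a,4,7,7a-hexahydro-1H-indene-4-carboxylic acid (trans-fused; C-4 epimers) | O=C1CC[C@H]2C(C(=O)O)C=CC[C@]12C | intermediate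
7 | (3aR,4S,7aS)-4,7a-dimethyl-1-oxo-2,3,3a,4,7,7a-hexahydro-1H-indene-4-carboxylic acid | O=C1CC[C@H]2[C@@](C)(C(=O)O)C=CC[C@]12C | intermediate (not isolated)
8 | methyl (3aR,4S,7aS)-4,7a-dimethyl-1-oxo-2,3,3a,4,7,7a-hexahydro-1H-indene-4-carboxylate | O=C1CC[C@H]2[C@@](C)(C(=O)OC)C=CC[C@]12C | intermediate
9 | but-3-yn-1-ol | C#CCCO | starting material
10 | trimethyl{[4-(trimethylsilyl)but-3-yn-1-yl]oxy}silane | C[Si](C)(C)C#CCCO[Si](C)(C)C | intermediate (not isolated)
11 | 4-(trimethylsilyl)but-3-yn-1-ol | C[Si](C)(C)C#CCCO | intermediate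
12 | 4-(trimethylsilyl)but-3-yn-1-yl trifluoromethanesulfonate | C[Si](C)(C)C#CCCOS(=O)(=O)C(F)(F)F | intermediate
13 | lithium alkoxide from addition of dibromomethyllithium to the ketone of 8 (carbinol epimers) | [Li+].[O-]C1(C(Br)Br)CC[C@H]2[C@@](C)(C(=O)OC)C=CC[C@]12C | intermediate (not isolated)
14 | lithium C-8/C-9 enolate of the ring-expanded decalone (methyl 1,4a-dimethyl-6-oxido-1,4,4a,7,8,8a-hexahydronaphthalene-1-carboxylate, stereocentres as in 16) | [Li+].[O-]C1=C[C@@]2(C)CC=C[C@](C)(C(=O)OC)[C@@H]2CC1 | intermediate (not isolated)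
15 | methyl (1S,4aS,5S,8aR)-1,4a-dimethyl-6-oxo-5-[4-(trimethylsilyl)but-3-yn-1-yl]-1,4,4a,5,6,7,8,8a-octahydronaphthalene-1-carboxylate (side chain α, C-9 epimer of 16) | C[Si](C)(C)C#CCC[C@@H]1C(=O)CC[C@H]2[C@@](C)(C(=O)OC)C=CC[C@]12C | intermediate (not isolated)
16 | methyl (1S,4aS,5R,8aR)-1,4a-dimethyl-6-oxo-5-[4-(trimethylsilyl)but-3-yn-1-yl]-1,4,4a,5,6,7,8,8a-octahydronaphthalene-1-carboxylate | C[Si](C)(C)C#CCC[C@H]1C(=O)CC[C@H]2[C@@](C)(C(=O)OC)C=CC[C@]12C | intermediate
17 | methyl (1S,4aS,5R,8aR)-1,4a-dimethyl-6-{[(trifluoromethyl)sulfonyl]oxy}-5-[4-(trimethylsilyl)but-3-yn-1-yl]-1,4,4a,5,8,8a-hexahydronaphthalene-1-carboxylate | C[Si](C)(C)C#CCC[C@H]1C(OS(=O)(=O)C(F)(F)F)=CC[C@H]2[C@@](C)(C(=O)OC)C=CC[C@]12C | intermediate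
18 | methyl (1S,4aR,5S,8aR)-1,4a,6-trimethyl-5-[4-(trimethylsilyl)but-3-yn-1-yl]-1,4,4a,5,8,8a-hexahydronaphthalene-1-carboxylate | C[Si](C)(C)C#CCC[C@H]1C(C)=CC[C@H]2[C@@](C)(C(=O)OC)C=CC[C@]12C | intermediate
19 | [(1S,4aR,5S,8aR)-1,4a,6-trimethyl-5-[4-(trimethylsilyl)but-3-yn-1-yl]-1,4,4a,5,8,8a-hexahydronaphthalen-1-yl]methanol | C[Si](C)(C)C#CCC[C@H]1C(C)=CC[C@H]2[C@@](C)(CO)C=CC[C@]12C | intermediate (not isolated)
20 | [(1S,4aR,5S,8aR)-5-(but-3-yn-1-yl)-1,4a,6-trimethyl-1,4,4a,5,8,8a-hexahydronaphthalen-1-yl]methanol | C#CCC[C@H]1C(C)=CC[C@H]2[C@@](C)(CO)C=CC[C@]12C | intermediate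
21 | E alkenyl(dimethyl)alane from 20, hydroxyl as its dimethylaluminium alkoxide | C[Al](C)/C=C(\C)CC[C@H]1C(C)=CC[C@H]2[C@@](C)(CO[Al](C)C)C=CC[C@]12C | intermediate (not isolated)
22 | (2E)-5-[(1S,4aR,5S,8aR)-5-(hydroxymethyl)-2,5,8a-trimethyl-1,4,4a,5,8,8a-hexahydronaphthalen-1-yl]-3-methylpent-2-en-1-ol | OC/C=C(\C)CC[C@H]1C(C)=CC[C@H]2[C@@](C)(CO)C=CC[C@]12C | intermediate
23 | 2α-(catecholboryl) derivative of 22 with both hydroxyls as catecholborate esters | O(B1Oc2ccccc2O1)C/C=C(\C)CC[C@H]1C(C)=CC[C@H]2[C@@](C)(COB3Oc4ccccc4O3)C[C@H](B3Oc4ccccc4O3)C[C@]12C | intermediate (not isolated)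
24 | (2E)-5-[(1S,4aR,5S,7R,8aR)-7-hydroxy-5-(hydroxymethyl)-2,5,8a-trimethyl-1,4,4a,5,6,7,8,8a-octahydronaphthalen-1-yl]-3-methylpent-2-en-1-ol | OC/C=C(\C)CC[C@H]1C(C)=CC[C@H]2[C@@](C)(CO)C[C@H](O)C[C@]12C | intermediate
25 | (2E)-5-[(1S,4aR,5S,7R,8aR)-7-hydroxy-5-(hydroxymethyl)-2,5,8a-trimethyl-1,4,4a,5,6,7,8,8a-octahydronaphthalen-1-yl]-3-methylpent-2-en-1-yl acetate | CC(=O)OC/C=C(\C)CC[C@H]1C(C)=CC[C@H]2[C@@](C)(CO)C[C@H](O)C[C@]12C | target

**Step count and risk**

Total step count: 12. Longest linear sequence: 10 steps (steps 1–3 and 6–12; steps 4 and 5 make the alkylating agent).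

The three steps most likely to fail:

Step 1 is the new step. The risks are 1,2- against 1,4-addition, α- against γ-attack of the doubly lithiated acid, and the level and sense of asymmetric induction. The fallback uses known chemistry, sets out from 1, 2 and 3 and comes back to the route at 7. Acid 2 is doubly deprotonated with lithium diisopropylamide alone, added to 1, and the enolate is allylated with 3 (conjugate addition of a carboxylic acid dianion, then enolate allylation). This gives 5 as a racemate, that is 5 together with its mirror image, the (1R,2R) keto acid F1. Ring-closing metathesis and the C-methylation of step 3 on the racemate carry along the mirror-image bicyclic acid F2 and the mirror-image methylated acid F3. The racemic methylated acid is resolved by fractional crystallisation with (R)-1-phenylethanamine: the (R)-1-phenylethanaminium salt of 7 F4 is separated from the (R)-1-phenylethanaminium salt of the mirror-image acid F5. Acidification of F4 returns 7 for the esterification that ends step 3.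

Step 6 carries three risks: migration of C-7 in place of the quaternary carbon, attack of n-butyllithium on the ester, and above all C-alkylation of the hindered enolate 14. The fallback sets out from 8 and comes back at 22. Enolate 14 is generated as in step 6 but trapped with Me3SiCl as the trimethylsilyl enol ether F6. Mukaiyama–Michael addition of F6 to but-3-en-2-one (TiCl4, CH2Cl2, −78 °C), then DBU, gives the 1,5-diketone F7. Horner–Wadsworth–Emmons olefination of the methyl ketone only (methyl (dimethoxyphosphoryl)acetate, NaH, THF; the minor Z isomer is removed by chromatography) gives the E enoate F8. KN(SiMe3)2 and PhNTf2 give the enol triflate F9, and ZnMe2 with Pd(PPh3)4 gives the methylated diester F10. Reduction of both ester groups of F10 with i-Bu2AlH gives diol 22. This fallback avoids the alkylation but still relies on the carbenoid migration.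

Step 11 carries three risks: a slow reaction at the hindered ring A alkene, competing reaction of the trisubstituted alkenes, and regiochemistry. The fallback sets out from 8 and comes back at 24; it costs two extra steps. The hydroxyl is introduced while the ring A alkene is the only alkene: the same RhCl(PPh3)3/catecholborane hydroboration and oxidation on 8 (ketones are tolerated under the catalysed conditions) gives the 2α-hydroxy keto ester F11. Et3SiCl and imidazole give the triethylsilyl ether F12. Steps 6 to 10 run on F12 give in turn the silyloxy decalone F13, the enol triflate F14, the methylated ester F15, the alkynyl alcohol F16 and the silyloxy diol F17. Pyridinium p-toluenesulfonate in methanol removes the triethylsilyl group of F17 and gives triol 24.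

**Further compounds**

F1 | step 1 | 2-[(1R,2R)-2-methyl-3-oxo-2-(prop-2-en-1-yl)cyclopentyl]but-3-enoic acid (mirror image of 5) | O=C1CC[C@H](C(C(=O)O)C=C)[C@@]1(C)CC=C
F2 | step 1 | (3aR,7aR)-7a-methyl-1-oxo-2,3,3a,4,7,7a-hexahydro-1H-indene-4-carboxylic acid (mirror image of 6) | O=C1CC[C@@H]2C(C(=O)O)C=CC[C@@]12C
F3 | step 1 | (3aS,4R,7aR)-4,7a-dimethyl-1-oxo-2,3,3a,4,7,7a-hexahydro-1H-indene-4-carboxylic acid (mirror image of 7) | O=C1CC[C@@H]2[C@](C)(C(=O)O)C=CC[C@@]12C
F4 | step 1 | (R)-1-phenylethanaminium salt of 7 | O=C1CC[C@H]2[C@@](C)(C(=O)[O-])C=CC[C@]12C.C[C@@H]([NH3+])c1ccccc1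
F5 | step 1 | (R)-1-phenylethanaminium salt of the mirror image of 7 | O=C1CC[C@@H]2[C@](C)(C(=O)[O-])C=CC[C@@]12C.C[C@@H]([NH3+])c1ccccc1
F6 | step 6 | trimethylsilyl enol ether of the ring-expanded decalone | C[Si](C)(C)OC1=C[C@@]2(C)CC=C[C@](C)(C(=O)OC)[C@@H]2CC1
F7 | step 6 | methyl (1S,4aS,5R,8aR)-1,4a-dimethyl-6-oxo-5-(3-oxobutyl)-1,4,4a,5,6,7,8,8a-octahydronaphthalene-1-carboxylate | CC(=O)CC[C@H]1C(=O)CC[C@H]2[C@@](C)(C(=O)OC)C=CC[C@]12C
F8 | step 6 | methyl (1S,4aS,5R,8aR)-5-[(3E)-5-methoxy-3-methyl-5-oxopent-3-en-1-yl]-1,4a-dimethyl-6-oxo-1,4,4a,5,6,7,8,8a-octahydronaphthalene-1-carboxylate | COC(=O)/C=C(\C)CC[C@H]1C(=O)CC[C@H]2[C@@](C)(C(=O)OC)C=CC[C@]12C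
F9 | step 6 | enol triflate of F8 (C-7=C-8) | COC(=O)/C=C(\C)CC[C@H]1C(OS(=O)(=O)C(F)(F)F)=CC[C@H]2[C@@](C)(C(=O)OC)C=CC[C@]12C
F10 | step 6 | methyl (1S,4aR,5S,8aR)-5-[(3E)-5-methoxy-3-methyl-5-oxopent-3-en-1-yl]-1,4a,6-trimethyl-1,4,4a,5,8,8a-hexahydronaphthalene-1-carboxylate | COC(=O)/C=C(\C)CC[C@H]1C(C)=CC[C@H]2[C@@](C)(C(=O)OC)C=CC[C@]12C
F11 | step 11 | methyl 2α-hydroxy analogue of 8 (trans-fused 6-hydroxy-4,7a-dimethyl-1-oxooctahydro-1H-indene-4-carboxylate) | O=C1CC[C@H]2[C@@](C)(C(=O)OC)C[C@H](O)C[C@]12C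
F12 | step 11 | triethylsilyl ether of F11 | O=C1CC[C@H]2[C@@](C)(C(=O)OC)C[C@H](O[Si](CC)(CC)CC)C[C@]12C
F13 | step 11 | 2α-triethylsilyloxy-2,3-dihydro analogue of 16 | C[Si](C)(C)C#CCC[C@H]1C(=O)CC[C@H]2[C@@](C)(C(=O)OC)C[C@H](O[Si](CC)(CC)CC)C[C@]12C
F14 | step 11 | 2α-triethylsilyloxy-2,3-dihydro analogue of 17 | C[Si](C)(C)C#CCC[C@H]1C(OS(=O)(=O)C(F)(F)F)=CC[C@H]2[C@@](C)(C(=O)OC)C[C@H](O[Si](CC)(CC)CC)C[C@]12C
F15 | step 11 | 2α-triethylsilyloxy-2,3-dihydro analogue of 18 | C[Si](C)(C)C#CCC[C@H]1C(C)=CC[C@H]2[C@@](C)(C(=O)OC)C[C@H](O[Si](CC)(CC)CC)C[C@]12C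
F16 | step 11 | 2α-triethylsilyloxy-2,3-dihydro analogue of 20 | C#CCC[C@H]1C(C)=CC[C@H]2[C@@](C)(CO)C[C@H](O[Si](CC)(CC)CC)C[C@]12C
F17 | step 11 | 2-O-triethylsilyl ether of triol 24 | OC/C=C(\C)CC[C@H]1C(C)=CC[C@H]2[C@@](C)(CO)C[C@H](O[Si](CC)(CC)CC)C[C@]12C
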